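## Structural features

Selaginellin consists of five six-membered carbocycles joined only by single bonds, one exocyclic C=C and one alkyne; no ring is fused. The central benzene ring A (positions written a1 to a6 here) carries on a1 the methide carbon Cm, which is the exocyclic carbon of a para-quinone methide (ring C) and also bears phenol ring D. Position a2 carries phenol ring B, a3 and a4 carry hydrogen, a5 carries CH2OH, and a6 carries the alkyne Cα≡Cβ that ends in phenol ring E. The molecule has no stereogenic centre, so no stereocentres stand next to each other and nothing has to be set. The fragile groups are the quinone methide (a 1,6-acceptor, sensitive to acid, base and redox reagents), three free phenols, a benzylic alcohol, and an electron-rich diarylalkyne that an oxygen on Cm could attack (5-exo or 6-endo). The real difficulty is the run of four different carbon substituents on a1, a2, a5 and a6, with the bulkiest one (Cm and its two rings) wedged between ring B and the alkyne. The chosen key step exploits two facts. The only hydrogen-bearing carbons, a3 and a4, are adjacent and so correspond to the two carbons of acetylene. Cm on a1 and Cα on a6 are ortho, and the quinone methide is the dehydrated form of a triaryl carbinol, so the carbinol oxygen can be tied to Cα at the carboxyl level as a 3,3-diarylphthalide that an ester-tethered diyne delivers.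

## Logic of the disconnections

**22 ⇒ 20 (through 21).** No skeletal bond is cut. Water is added back across the quinone methide (Cm=C of ring C becomes Cm–OH plus a phenol), and the hydroxyl groups are traced back to three aryl sulfonates and one silyl ether. The reason is that a triaryl carbinol with para-hydroxyl groups on rings C and D loses water under mild acid, so the electrophilic quinone methide is never carried through a step. The gain is that every earlier intermediate is an ordinary carbinol or lactone. The demand is that the hot hydroxide needed for S–O cleavage must not add the Cm alkoxide to the alkyne, and that the acid stage stays mild enough to spare the electron-rich alkyne.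

**20 ⇒ 19 + 3.** The bond Cβ–ring E is cut. It is the standard aryl–alkynyl bond of a Sonogashira coupling, and 3 can be used without protection. The gain is that ring E and one protecting-group operation disappear. The demand is a coupling at room temperature beside the free Cm–OH.

**19 ⇒ 17 (through 18).** The bond Cα≡Cβ is cut: Cβ is removed and Cα returns to the aldehyde/lactol level. A one-carbon diazophosphonate homologation makes the alkyne from the carbonyl carbon on a6, so the former lactone carbon becomes Cα. The gain is that the alkyne is linked to the carbonyl of a phthalide. The demand is that 17 opens to 18 although its gem-diaryl substitution favours the ring.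

**17 ⇒ 16.** No skeletal bond is cut; the oxidation level is raised to the lactone, which is what the cycloaddition delivers. The demand is delivery of a single hydride with the sulfonates and the silyl ether untouched.

**16 ⇒ 14 + 15.** Three bonds of ring A are cut (a1–a6, a2–a3, a4–a5), which opens ring A and the lactone. The unsubstituted a3–a4 unit is 15, and the O–C(=O) tether between Cm and Cα forces a1 to bond to a6, so the positions of all four substituents follow from the connectivity of 14. The gain is that a tetrasubstituted benzene and a lactone with a quaternary carbon reduce to an acyclic ester and a C2 gas. The demand is that cross-cyclotrimerisation outruns dimerisation of 14 and oligomerisation of 15, and that the tertiary, doubly benzylic propargylic ester neither ionises nor rearranges on the metal. The design of 14 answers this in two ways: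
- All three aryl rings carry sulfonates. Rings C and D sit on the carbinol carbon. Ring B is included because the propargylic cation is conjugated through the alkyne to ring B, where a donor ether would stabilise its allenyl form.
- The primary oxygen is a silyl ether, so the last step needs only dilute acid, and no formaldehyde-releasing acetal or chloromethyl ether reagent is involved.

**14 ⇒ 6 + 2 + 10 (through 11, 12, 13).** The bonds Cm–C(sp) and ester O–acyl are cut. Both are made in one flask: acetylide addition to a symmetric diaryl ketone creates Cm while it is still unhindered, and the alkoxide is acylated directly. The gain is three simple fragments. The demand is a base that does not attack sulfonates, acylation of a crowded tertiary alkoxide in preference to conjugate addition, and acid activation without HCl.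

**6 ⇒ 4 ⇒ 3; 2 ⇒ 1; 10 ⇒ 8 ⇒ 7.** The cuts are an aryl–alkynyl bond (Sonogashira coupling with a silyl-capped C2 unit), S–O bonds, the alkynyl–CO2H bond (carboxylation) and an Si–O bond. The gain is that everything reaches purchasable phenols and 7. The demand is coupling at C–I only, and isolation of the acid without loss of the silyl ether.

## Other disconnections considered

**Alternative 1:** The cut is the two bonds from Cm to rings C and D. In the forward step the ring A aldehyde A2 would be condensed in a strong sulfonic acid with two molecules of phenol A3, each reacting at its para position, to give the triarylmethane A1. Later steps would be a Sonogashira coupling at the chloride, ester reduction, and dehydrogenation of Cm–H to the quinone methide.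
- In favour: rings C and D need no protecting groups and no organometallic reagent, and the oxidation level of Cm is reached by one late oxidation.
- Against: the aldehyde carbon lies between ring B and chlorine, so the second arylation builds a very crowded centre. The intermediate diarylmethyl cation has ring B ortho to it and could close to a 9-arylfluorene instead of taking the second phenol. Phenol can also react ortho. The later coupling would have to occur at an aryl chloride flanked on both sides. A2, with four contiguous substituents, still has to be made by classical arene chemistry.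
- Comparison: Alternative 1 is the better plan on protecting-group economy, and it avoids acetylene gas, the ionisable propargylic ester and any base step next to the alkyne. It is worse on structure, because the substitution pattern of ring A rests on directing effects in a preformed arene, whereas the chosen plan fixes it by connectivity. It is worse on mechanism, because a cationic cyclisation competes. Its step count is probably similar once A2 is counted.

**Alternative 2:** The cut is Cα≡Cβ together with Cβ–ring E. In the forward step [diazo(trimethylsilyl)methyl]lithium A6 would add to the diaryl ketone A5. Elimination to the diazoalkene, loss of nitrogen and a 1,2-aryl shift of the alkylidene carbene (Fritsch–Buttenberg–Wiechell type) would give alkyne A4.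
- In favour: the alkyne and ring E arrive without palladium or copper, ring E enters as a robust aroyl group, and A4 is one acid step from the target.
- Against: the ketone in A5 lies between C(OH)Ar2 and CH2OH, and both hydroxyls can add to it as five-membered hemiketals, which masks the carbonyl and consumes reagent. The di-ortho-substituted ketone is hindered towards the bulky anion. The carbene is generated next to two alkoxides, which could capture it. A5 already contains the complete substitution pattern of ring A, so the main difficulty is only moved upstream.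
- Comparison: the two plans are equal in principle at this stage, since both turn a carbonyl carbon on a6 into Cα by a diazo-based homologation. Alternative 2 is better there in step economy (one operation instead of homologation plus coupling), and its endgame needs only acid, which is better than the hydroxide stage of the chosen plan. Overall it is worse, because it does not say how ring A is assembled and its key carbonyl is likely masked.

**Alternative 3:** The cut is a2–a3 and a1–a6. In the forward step the dienyne A8 and the ynone A9 would combine in a [4+2] cycloaddition to the racemic 1,4-cyclohexadiene A7, whose single stereocentre at a6 disappears on dehydrogenation to the arene. Addition of a ring C aryl metal to the ketone and acid treatment would follow.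
- In favour: ring A is built from acyclic pieces with rings B, D and E and the alkyne already in place, no metal is needed, and the aromatisation is easy.
- Against: regiochemistry is not enforced. The alkynyl group at the diene terminus directs in the needed "ortho" sense, but the CH2OMOM group on the neighbouring diene carbon directs in the opposite "para" sense. The β-aryl ynone is a sluggish dienophile, and forcing conditions invite polymerisation of A8 or reaction through its enyne unit. A8 must be geometrically pure. Cm would be created late, by addition to a diaryl ketone flanked by two ortho substituents.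
- Comparison: Alternative 3 is the equal of the chosen plan in concept (ring A made de novo, two of its bonds being a1–a6 and a2–a3). It is the better plan on paper in step count, because no lactone-to-alkyne stretch is needed. It is worse in regiocontrol (competing directing effects against a tether plus the symmetric 15) and in the timing of Cm (late and crowded against early and unhindered).

Key step: step 7

Remarks on the chemistry:
- Selaginellin has no stereogenic centre, and the target SMILES defines no axis or helix, so no stereocontrol is planned. Lactol 17 is formed and used as a racemate.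
- Ts = 4-methylbenzenesulfonyl, TBS = tert-butyldimethylsilyl, MOM = methoxymethyl.
- The structures of the diyne and the phthalide were checked atom by atom against the bond map of the key step (a1–a6, a2–a3, a4–a5) and are consistent with it. The only changes are to protecting groups: a sulfonate on ring B and a silyl ether on the primary oxygen.

## Route

Step 1
Reactants: 1 4,4'-dihydroxybenzophenone
Product: 2 4,4'-bis(tosyloxy)benzophenone
Conditions: TsCl (2.3 equiv), Et3N, DMAP (cat.), CH2Cl2, 0 °C to rt
Reagents that add atoms: p-toluenesulfonyl chloride, Cc1ccc(cc1)S(Cl)(=O)=O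
Why: DMAP-catalysed O-sulfonylation of both phenols; the sulfonates survive the later acetylide and hydride steps and, as acceptors, make the tertiary propargylic ester of 14 reluctant to ionise.

Step 2
Reactants: 3 4-iodophenol
Product: 4 4-iodophenyl 4-methylbenzenesulfonate
Conditions: TsCl (1.1 equiv), Et3N, DMAP (cat.), CH2Cl2, 0 °C to rt
Reagents that add atoms: p-toluenesulfonyl chloride, Cc1ccc(cc1)S(Cl)(=O)=O
Why: O-tosylation of the phenol leaves the C–I bond untouched; the sulfonate matches those of rings C and D, so one hydroxide treatment later removes all three.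

Step 3
Reactants: 4 4-iodophenyl 4-methylbenzenesulfonate
Product: 6 4-ethynylphenyl 4-methylbenzenesulfonate, via silylalkyne 5 (not isolated)
Conditions: Me3SiC≡CH (1.2 equiv), PdCl2(PPh3)2 (2 mol %), CuI (4 mol %), Et3N/THF, rt; filtration; then K2CO3 (0.2 equiv), MeOH/THF, 0 °C
Reagents that add atoms: ethynyltrimethylsilane, C#C[Si](C)(C)C
Why: Sonogashira coupling should occur only at C–I, because aryl sulfonates of this kind do not add to the zerovalent palladium formed from PdCl2(PPh3)2 at room temperature; brief catalytic methanolysis then removes the silyl cap without cleaving the S–O bond.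

Step 4
Reactants: 7 propargyl alcohol
Product: 8 tert-butyldimethyl(prop-2-yn-1-yloxy)silane
Conditions: TBSCl, imidazole, CH2Cl2, 0 °C to rt
Reagents that add atoms: tert-butyldimethylsilyl chloride, CC(C)(C)[Si](C)(C)Cl
Why: Imidazole-mediated silylation of a primary alcohol; the silyl ether should survive organolithium, rhodium, hydride and carbonate/methanol conditions and leave at the end under dilute acid; 8 is also sold, in which case this step falls away.

Step 5
Reactants: 8 tert-butyldimethyl(prop-2-yn-1-yloxy)silane
Product: 10 4-[(tert-butyldimethylsilyl)oxy]but-2-ynoic acid, via lithium acetylide 9 (not isolated)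
Conditions: n-BuLi, THF, −78 °C; CO2 (g), −78 to 0 °C; cold 1 M HCl to pH 3
Reagents that add atoms: carbon dioxide, O=C=O
Why: Deprotonation of the terminal alkyne and carboxylation of the lithium acetylide; short, cold acidification to pH 3 should free the acid without loss of the silyl ether.

Step 6
Reactants: 6 4-ethynylphenyl 4-methylbenzenesulfonate; 2 4,4'-bis(tosyloxy)benzophenone; 10 4-[(tert-butyldimethylsilyl)oxy]but-2-ynoic acid
Product: 14 1,1,3-tris[4-(tosyloxy)phenyl]prop-2-yn-1-yl 4-[(tert-butyldimethylsilyl)oxy]but-2-ynoate, via lithium acetylide 11 (not isolated), via lithium alkoxide 12 (not isolated), via acid chloride 13 (not isolated)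
Conditions: 6, LiN(SiMe3)2, THF, −78 °C; then 2, −78 to −20 °C; then 13 (from 10, 1-chloro-N,N,2-trimethylprop-1-en-1-amine, CH2Cl2, 0 °C to rt; 1.3 equiv), −78 to 0 °C; pH 7 buffer; Et3N-deactivated silica
Reagents that add atoms: none
Why: LiN(SiMe3)2 deprotonates the arylalkyne but is too hindered to attack S–O bonds, and 1,2-addition of the acetylide to the activated, non-enolisable ketone gives the tertiary alkoxide. Trapping that alkoxide as its lithium salt with an acid chloride is the reliable way to acylate a crowded tertiary carbinol. The chloroenamine makes the acid chloride under neutral conditions, so neither HCl nor a nucleophilic catalyst meets the ynoate.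

Step 7
Reactants: 14 1,1,3-tris[4-(tosyloxy)phenyl]prop-2-yn-1-yl 4-[(tert-butyldimethylsilyl)oxy]but-2-ynoate; 15 acetylene
Product: 16 7-{[(tert-butyldimethylsilyl)oxy]methyl}-3,3,4-tris[4-(tosyloxy)phenyl]isobenzofuran-1(3H)-one
Conditions: RhCl(PPh3)3 (10 mol %), HC≡CH (1 atm, balloon, passed through a −78 °C trap), toluene, 60 °C, 14 added slowly by syringe pump
Reagents that add atoms: none
Why: After loss of a phosphine, monovalent rhodium binds both alkynes of 14 and couples them oxidatively to a trivalent rhodacyclopentadiene; this forms a1–a6 and closes the five-membered lactone through the three-atom C–O–C(=O) tether. Then 15 coordinates and inserts into a Rh–C bond, and reductive elimination forms a2–a3 and a4–a5, closing ring A in an overall [2+2+2] cycloaddition and returning monovalent rhodium. The closest known reaction type is the rhodium- or ruthenium-catalysed cyclotrimerisation of ester-tethered 1,6-diynes with monoalkynes to phthalides; a diyne substituted at both termini and carrying a quaternary propargylic carbon lies at the demanding end of that class. No stereocentre is formed. There is no regiochemical question, because 15 is symmetric and the tether decides which alkyne carbons meet. The selectivity needed is cross- over homo-cyclotrimerisation; the intramolecular first coupling, an acetylene-saturated solution and slow addition of 14 should secure it. The propargylic C–O bond should stay intact because the chloride complex is neutral, the solvent is non-polar, and all three aryl rings carry acceptor sulfonates. Aromatisation provides the driving force.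

Step 8
Reactants: 16 7-{[(tert-butyldimethylsilyl)oxy]methyl}-3,3,4-tris[4-(tosyloxy)phenyl]isobenzofuran-1(3H)-one
Product: 17 7-{[(tert-butyldimethylsilyl)oxy]methyl}-3,3,4-tris[4-(tosyloxy)phenyl]-1,3-dihydroisobenzofuran-1-ol (racemic at C1)
Conditions: i-Bu2AlH (1.3 equiv), CH2Cl2, −78 °C; aqueous potassium sodium tartrate
Reagents that add atoms: none
Why: Partial reduction of a lactone to a lactol: one hydride is delivered at −78 °C and the aluminium lactolate persists until work-up; aryl sulfonates and the silyl ether are inert, and the new lactol carbon, formed without control as a racemate, is destroyed in step 9.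

Step 9
Reactants: 17 7-{[(tert-butyldimethylsilyl)oxy]methyl}-3,3,4-tris[4-(tosyloxy)phenyl]-1,3-dihydroisobenzofuran-1-ol
Product: 19 {2-ethynyl-3-{[(tert-butyldimethylsilyl)oxy]methyl}-6-[4-(tosyloxy)phenyl]phenyl}bis[4-(tosyloxy)phenyl]methanol, via hydroxy aldehyde 18 (not isolated)
Conditions: dimethyl (1-diazo-2-oxopropyl)phosphonate (2.5 equiv), K2CO3 (3 equiv), MeOH/THF, 0 °C to rt
Reagents that add atoms: dimethyl (1-diazo-2-oxopropyl)phosphonate, CC(=O)C(=[N+]=[N-])P(=O)(OC)OC
Why: Ohira–Bestmann variant of the Seyferth–Gilbert homologation, known for lactols: 17 equilibrates with aldehyde 18, which the diazomethylphosphonate anion formed in the flask converts, through the diazoalkene and a 1,2-hydrogen shift of the alkylidene carbene, into the terminal alkyne. The former lactone carbon becomes Cα and the reagent supplies Cβ.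

Step 10
Reactants: 19 {2-ethynyl-3-{[(tert-butyldimethylsilyl)oxy]methyl}-6-[4-(tosyloxy)phenyl]phenyl}bis[4-(tosyloxy)phenyl]methanol; 3 4-iodophenol
Product: 20 {3-{[(tert-butyldimethylsilyl)oxy]methyl}-2-[(4-hydroxyphenyl)ethynyl]-6-[4-(tosyloxy)phenyl]phenyl}bis[4-(tosyloxy)phenyl]methanol
Conditions: 3 (1.5 equiv), PdCl2(PPh3)2 (5 mol %), CuI (5 mol %), Et3N/THF (degassed), rt
Reagents that add atoms: none
Why: Sonogashira coupling of a terminal alkyne with an aryl iodide, which tolerates free phenols and tertiary alcohols; room temperature is chosen to keep the Cm hydroxyl from adding across the alkyne. Using 3 unprotected saves a step and makes ring E a phenoxide in step 11.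

Step 11
Reactants: 20 {3-{[(tert-butyldimethylsilyl)oxy]methyl}-2-[(4-hydroxyphenyl)ethynyl]-6-[4-(tosyloxy)phenyl]phenyl}bis[4-(tosyloxy)phenyl]methanol
Product: 22 selaginellin, via tetraphenol carbinol 21 (not isolated)
Conditions: KOH (excess), MeOH/THF/H2O, 60 °C; then aqueous HCl to pH 1, rt; NaOAc buffer to pH 5 on work-up
Reagents that add atoms: none
Why: Hydroxide attacks sulfur of the three aryl sulfonates (saponification of aryl tosylates), while ring E, already a phenoxide, makes the alkyne a poor acceptor for the neighbouring alkoxide. Acid then cleaves the primary silyl ether and ionises the carbinol to a highly stabilised cation, which loses a phenolic proton to give the para-quinone methide (fuchsone formation by dehydration); any silyl ether lost in the basic stage converges to the same product.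

## Compound list

1 | 4,4'-dihydroxybenzophenone | O=C(c1ccc(O)cc1)c1ccc(O)cc1 | starting material
2 | 4,4'-bis(tosyloxy)benzophenone | O=C(c1ccc(OS(=O)(=O)c2ccc(C)cc2)cc1)c1ccc(OS(=O)(=O)c2ccc(C)cc2)cc1 | intermediate
3 | 4-iodophenol | Oc1ccc(I)cc1 | starting material
4 | 4-iodophenyl 4-methylbenzenesulfonate | Cc1ccc(cc1)S(=O)(=O)Oc1ccc(I)cc1 | intermediate
5 | 4-[(trimethylsilyl)ethynyl]phenyl 4-methylbenzenesulfonate | Cc1ccc(cc1)S(=O)(=O)Oc1ccc(C#C[Si](C)(C)C)cc1 | intermediate
6 | 4-ethynylphenyl 4-methylbenzenesulfonate | Cc1ccc(cc1)S(=O)(=O)Oc1ccc(C#C)cc1 | intermediate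
7 | propargyl alcohol | C#CCO | starting material
8 | tert-butyldimethyl(prop-2-yn-1-yloxy)silane | C#CCO[Si](C)(C)C(C)(C)C | intermediate
9 | lithium 3-[(tert-butyldimethylsilyl)oxy]prop-1-yn-1-ide | [Li]C#CCO[Si](C)(C)C(C)(C)C | intermediate
10 | 4-[(tert-butyldimethylsilyl)oxy]but-2-ynoic acid | CC(C)(C)[Si](C)(C)OCC#CC(=O)O | intermediate
11 | lithium [4-(tosyloxy)phenyl]ethynide | [Li]C#Cc1ccc(OS(=O)(=O)c2ccc(C)cc2)cc1 | intermediate
12 | lithium 1,1,3-tris[4-(tosyloxy)phenyl]prop-2-yn-1-olate | [Li+].[O-]C(C#Cc1ccc(OS(=O)(=O)c2ccc(C)cc2)cc1)(c1ccc(OS(=O)(=O)c2ccc(C)cc2)cc1)c1ccc(OS(=O)(=O)c2ccc(C)cc2)cc1 | intermediate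
13 | 4-[(tert-butyldimethylsilyl)oxy]but-2-ynoyl chloride | CC(C)(C)[Si](C)(C)OCC#CC(Cl)=O | intermediate
14 | 1,1,3-tris[4-(tosyloxy)phenyl]prop-2-yn-1-yl 4-[(tert-butyldimethylsilyl)oxy]but-2-ynoate | CC(C)(C)[Si](C)(C)OCC#CC(=O)OC(C#Cc1ccc(OS(=O)(=O)c2ccc(C)cc2)cc1)(c1ccc(OS(=O)(=O)c2ccc(C)cc2)cc1)c1ccc(OS(=O)(=O)c2ccc(C)cc2)cc1 | intermediate
15 | acetylene | C#C | starting material
16 | 7-{[(tert-butyldimethylsilyl)oxy]methyl}-3,3,4-tris[4-(tosyloxy)phenyl]isobenzofuran-1(3H)-one | O=C1OC(c2ccc(OS(=O)(=O)c3ccc(C)cc3)cc2)(c2ccc(OS(=O)(=O)c3ccc(C)cc3)cc2)c2c(-c3ccc(OS(=O)(=O)c4ccc(C)cc4)cc3)ccc(CO[Si](C)(C)C(C)(C)C)c21 | intermediate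
17 | 7-{[(tert-butyldimethylsilyl)oxy]methyl}-3,3,4-tris[4-(tosyloxy)phenyl]-1,3-dihydroisobenzofuran-1-ol (racemic) | OC1OC(c2ccc(OS(=O)(=O)c3ccc(C)cc3)cc2)(c2ccc(OS(=O)(=O)c3ccc(C)cc3)cc2)c2c(-c3ccc(OS(=O)(=O)c4ccc(C)cc4)cc3)ccc(CO[Si](C)(C)C(C)(C)C)c21 | intermediate
18 | 2-{hydroxybis[4-(tosyloxy)phenyl]methyl}-6-{[(tert-butyldimethylsilyl)oxy]methyl}-3-[4-(tosyloxy)phenyl]benzaldehyde | O=Cc1c(CO[Si](C)(C)C(C)(C)C)ccc(-c2ccc(OS(=O)(=O)c3ccc(C)cc3)cc2)c1C(O)(c1ccc(OS(=O)(=O)c2ccc(C)cc2)cc1)c1ccc(OS(=O)(=O)c2ccc(C)cc2)cc1 | intermediate
19 | {2-ethynyl-3-{[(tert-butyldimethylsilyl)oxy]methyl}-6-[4-(tosyloxy)phenyl]phenyl}bis[4-(tosyloxy)phenyl]methanol | C#Cc1c(CO[Si](C)(C)C(C)(C)C)ccc(-c2ccc(OS(=O)(=O)c3ccc(C)cc3)cc2)c1C(O)(c1ccc(OS(=O)(=O)c2ccc(C)cc2)cc1)c1ccc(OS(=O)(=O)c2ccc(C)cc2)cc1 | intermediate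
20 | {3-{[(tert-butyldimethylsilyl)oxy]methyl}-2-[(4-hydroxyphenyl)ethynyl]-6-[4-(tosyloxy)phenyl]phenyl}bis[4-(tosyloxy)phenyl]methanol | Oc1ccc(cc1)C#Cc1c(CO[Si](C)(C)C(C)(C)C)ccc(-c2ccc(OS(=O)(=O)c3ccc(C)cc3)cc2)c1C(O)(c1ccc(OS(=O)(=O)c2ccc(C)cc2)cc1)c1ccc(OS(=O)(=O)c2ccc(C)cc2)cc1 | intermediate
21 | {3-{[(tert-butyldimethylsilyl)oxy]methyl}-6-(4-hydroxyphenyl)-2-[(4-hydroxyphenyl)ethynyl]phenyl}bis(4-hydroxyphenyl)methanol | Oc1ccc(cc1)C#Cc1c(CO[Si](C)(C)C(C)(C)C)ccc(-c2ccc(O)cc2)c1C(O)(c1ccc(O)cc1)c1ccc(O)cc1 | intermediate
22 | selaginellin, 4-{[3-(hydroxymethyl)-6-(4-hydroxyphenyl)-2-[(4-hydroxyphenyl)ethynyl]phenyl](4-hydroxyphenyl)methylidene}cyclohexa-2,5-dien-1-one | O=C1C=CC(=C(c2ccc(O)cc2)c2c(-c3ccc(O)cc3)ccc(CO)c2C#Cc2ccc(O)cc2)C=C1 | target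

## Step count and least certain steps

Total step count: 11. Longest linear sequence: 8 steps (steps 2, 3, 6, 7, 8, 9, 10, 11 from 3; equally steps 4, 5, 6 to 11 from 7).

**Step 7 (key step).** Two processes are most likely to interfere. The first is ionisation or a metal-assisted 1,3-acyloxy shift of the tertiary propargylic ester on heating. The second is slow cyclometallation, because both alkyne termini are substituted, which would let oligomerisation of acetylene use up the catalyst. The fallback replaces the ester tether by an ether tether, which cannot ionise and belongs to the most reliable class of 1,6-diynes, and restores the carbonyl afterwards. It sets out from 8 and from alkoxide 12 and comes back at 16.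
- 8 would be deprotonated (n-BuLi) and hydroxymethylated with paraformaldehyde to 4-[(tert-butyldimethylsilyl)oxy]but-2-yn-1-ol F1.
- An Appel reaction (CBr4, PPh3) would give [(4-bromobut-2-yn-1-yl)oxy](tert-butyl)dimethylsilane F2.
- Alkoxide 12, generated as in step 6, would be O-alkylated in the same flask by F2 (DMPU, Bu4NI) to the dipropargyl ether tert-butyldimethyl[(4-{[1,1,3-tris(4-tosyloxyphenyl)prop-2-yn-1-yl]oxy}but-2-yn-1-yl)oxy]silane F3.
- F3 and 15 with RhCl(PPh3)3 would give 4-{[(tert-butyldimethylsilyl)oxy]methyl}-1,1,7-tris[4-(tosyloxy)phenyl]-1,3-dihydroisobenzofuran F4.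
- Oxidation of the ring CH2 of F4 (KMnO4 on CuSO4·5H2O, CH2Cl2, a reagent that takes cyclic benzylic ethers to lactones) would lead to 16. The selectivity to watch is the ring CH2 against the silyloxymethyl CH2.

**Step 9.** The gem-diaryl lactol may open too slowly, so the diazophosphonate anion decays before it meets the aldehyde; prolonged carbonate/methanol could also begin to methanolyse the sulfonates. The fallback uses a strongly basic, irreversible olefination, the classical way to pull lactols open, followed by elimination. It sets out from 17 and comes back at 19.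
- A Wittig reaction with Ph3P=CHCl (from (chloromethyl)triphenylphosphonium chloride and NaN(SiMe3)2, THF, −78 °C to rt) would give {2-(2-chloroethenyl)-3-{[(tert-butyldimethylsilyl)oxy]methyl}-6-[4-(tosyloxy)phenyl]phenyl}bis[4-(tosyloxy)phenyl]methanol F5 as an E/Z mixture.
- Dehydrochlorination with KOt-Bu in THF at 0 °C would give 19.

**Step 10.** Copper- or palladium-promoted addition of the Cm hydroxyl across the alkyne (5-exo or 6-endo cycloisomerisation) and oxidative homocoupling of the alkyne are the likely failures. The fallback removes the free hydroxyl before the coupling. It sets out from 19 and comes back at 22.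
- Silylation (Me3SiOTf, 2,6-lutidine, CH2Cl2, −78 °C) would give {[2-ethynyl-3-{[(tert-butyldimethylsilyl)oxy]methyl}-6-[4-(tosyloxy)phenyl]phenyl]bis[4-(tosyloxy)phenyl]methoxy}trimethylsilane F6.
- Sonogashira coupling with 3 would give {[3-{[(tert-butyldimethylsilyl)oxy]methyl}-2-[(4-hydroxyphenyl)ethynyl]-6-[4-(tosyloxy)phenyl]phenyl]bis[4-(tosyloxy)phenyl]methoxy}trimethylsilane F7.
- F7 would be taken through the two stages of step 11, where base and acid remove the trimethylsilyl group together with the sulfonates and the other silyl ether, to give 22.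

**Step 11.** During the hot hydroxide stage the tertiary alkoxide may add to the alkyne before ring E's phenoxide has deactivated it enough. In the acid stage, hydration of the electron-rich alkyne or Friedel–Crafts closure of the Cm cation onto ring B could compete if the acid is too strong or too warm. The fallback removes the sulfonates while the carbinol oxygen is still locked in the lactone and uses acetals from there on, so the endgame needs acid only. It sets out from 16 and comes back at 22.
- KOH in MeOH/THF/H2O, then NH4Cl to pH 7 (the lactone re-closes on neutralisation), would give 7-{[(tert-butyldimethylsilyl)oxy]methyl}-3,3,4-tris(4-hydroxyphenyl)isobenzofuran-1(3H)-one F8.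
- MOMCl and i-Pr2NEt would give 7-{[(tert-butyldimethylsilyl)oxy]methyl}-3,3,4-tris[4-(methoxymethoxy)phenyl]isobenzofuran-1(3H)-one F9.
- i-Bu2AlH would give the lactol 7-{[(tert-butyldimethylsilyl)oxy]methyl}-3,3,4-tris[4-(methoxymethoxy)phenyl]-1,3-dihydroisobenzofuran-1-ol F10.
- Ohira–Bestmann homologation would give {2-ethynyl-3-{[(tert-butyldimethylsilyl)oxy]methyl}-6-[4-(methoxymethoxy)phenyl]phenyl}bis[4-(methoxymethoxy)phenyl]methanol F11.
- Sonogashira coupling with 3 would give {3-{[(tert-butyldimethylsilyl)oxy]methyl}-2-[(4-hydroxyphenyl)ethynyl]-6-[4-(methoxymethoxy)phenyl]phenyl}bis[4-(methoxymethoxy)phenyl]methanol F12.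
- Aqueous HCl in MeOH would remove the three acetals and the silyl ether and dehydrate the carbinol to 22.

**Step 6.** Acylation of the crowded tertiary alkoxide may be incomplete, the alkoxide may add in a conjugate sense to the ynoyl chloride, or sulfonyl transfer may occur; the ester may also ionise on acidic silica. The fallback separates addition from acylation and replaces anion trapping by a neutral coupling. It sets out from 12 and comes back at 14.
- Quenching 12 with NH4Cl would give 1,1,3-tris[4-(tosyloxy)phenyl]prop-2-yn-1-ol F13.
- Steglich esterification of isolated F13 with 10 (DCC, DMAP cat., CH2Cl2, 0 °C) would give 14.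

## Further compounds

F1 | step 7 | 4-[(tert-butyldimethylsilyl)oxy]but-2-yn-1-ol | CC(C)(C)[Si](C)(C)OCC#CCO
F2 | step 7 | [(4-bromobut-2-yn-1-yl)oxy](tert-butyl)dimethylsilane | CC(C)(C)[Si](C)(C)OCC#CCBr
F3 | step 7 | tert-butyldimethyl[(4-{[1,1,3-tris(4-tosyloxyphenyl)prop-2-yn-1-yl]oxy}but-2-yn-1-yl)oxy]silane | CC(C)(C)[Si](C)(C)OCC#CCOC(C#Cc1ccc(OS(=O)(=O)c2ccc(C)cc2)cc1)(c1ccc(OS(=O)(=O)c2ccc(C)cc2)cc1)c1ccc(OS(=O)(=O)c2ccc(C)cc2)cc1
F4 | step 7 | 4-{[(tert-butyldimethylsilyl)oxy]methyl}-1,1,7-tris[4-(tosyloxy)phenyl]-1,3-dihydroisobenzofuran | C1OC(c2ccc(OS(=O)(=O)c3ccc(C)cc3)cc2)(c2ccc(OS(=O)(=O)c3ccc(C)cc3)cc2)c2c(-c3ccc(OS(=O)(=O)c4ccc(C)cc4)cc3)ccc(CO[Si](C)(C)C(C)(C)C)c21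
F5 | step 9 | {2-(2-chloroethenyl)-3-{[(tert-butyldimethylsilyl)oxy]methyl}-6-[4-(tosyloxy)phenyl]phenyl}bis[4-(tosyloxy)phenyl]methanol (E/Z mixture) | ClC=Cc1c(CO[Si](C)(C)C(C)(C)C)ccc(-c2ccc(OS(=O)(=O)c3ccc(C)cc3)cc2)c1C(O)(c1ccc(OS(=O)(=O)c2ccc(C)cc2)cc1)c1ccc(OS(=O)(=O)c2ccc(C)cc2)cc1
F6 | step 10 | {[2-ethynyl-3-{[(tert-butyldimethylsilyl)oxy]methyl}-6-[4-(tosyloxy)phenyl]phenyl]bis[4-(tosyloxy)phenyl]methoxy}trimethylsilane | C#Cc1c(CO[Si](C)(C)C(C)(C)C)ccc(-c2ccc(OS(=O)(=O)c3ccc(C)cc3)cc2)c1C(O[Si](C)(C)C)(c1ccc(OS(=O)(=O)c2ccc(C)cc2)cc1)c1ccc(OS(=O)(=O)c2ccc(C)cc2)cc1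
F7 | step 10 | {[3-{[(tert-butyldimethylsilyl)oxy]methyl}-2-[(4-hydroxyphenyl)ethynyl]-6-[4-(tosyloxy)phenyl]phenyl]bis[4-(tosyloxy)phenyl]methoxy}trimethylsilane | Oc1ccc(cc1)C#Cc1c(CO[Si](C)(C)C(C)(C)C)ccc(-c2ccc(OS(=O)(=O)c3ccc(C)cc3)cc2)c1C(O[Si](C)(C)C)(c1ccc(OS(=O)(=O)c2ccc(C)cc2)cc1)c1ccc(OS(=O)(=O)c2ccc(C)cc2)cc1
F8 | step 11 | 7-{[(tert-butyldimethylsilyl)oxy]methyl}-3,3,4-tris(4-hydroxyphenyl)isobenzofuran-1(3H)-one | O=C1OC(c2ccc(O)cc2)(c2ccc(O)cc2)c2c(-c3ccc(O)cc3)ccc(CO[Si](C)(C)C(C)(C)C)c21
F9 | step 11 | 7-{[(tert-butyldimethylsilyl)oxy]methyl}-3,3,4-tris[4-(methoxymethoxy)phenyl]isobenzofuran-1(3H)-one | O=C1OC(c2ccc(OCOC)cc2)(c2ccc(OCOC)cc2)c2c(-c3ccc(OCOC)cc3)ccc(CO[Si](C)(C)C(C)(C)C)c21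
F10 | step 11 | 7-{[(tert-butyldimethylsilyl)oxy]methyl}-3,3,4-tris[4-(methoxymethoxy)phenyl]-1,3-dihydroisobenzofuran-1-ol (racemic) | OC1OC(c2ccc(OCOC)cc2)(c2ccc(OCOC)cc2)c2c(-c3ccc(OCOC)cc3)ccc(CO[Si](C)(C)C(C)(C)C)c21
F11 | step 11 | {2-ethynyl-3-{[(tert-butyldimethylsilyl)oxy]methyl}-6-[4-(methoxymethoxy)phenyl]phenyl}bis[4-(methoxymethoxy)phenyl]methanol | C#Cc1c(CO[Si](C)(C)C(C)(C)C)ccc(-c2ccc(OCOC)cc2)c1C(O)(c1ccc(OCOC)cc1)c1ccc(OCOC)cc1
F12 | step 11 | {3-{[(tert-butyldimethylsilyl)oxy]methyl}-2-[(4-hydroxyphenyl)ethynyl]-6-[4-(methoxymethoxy)phenyl]phenyl}bis[4-(methoxymethoxy)phenyl]methanol | Oc1ccc(cc1)C#Cc1c(CO[Si](C)(C)C(C)(C)C)ccc(-c2ccc(OCOC)cc2)c1C(O)(c1ccc(OCOC)cc1)c1ccc(OCOC)cc1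
F13 | step 6 | 1,1,3-tris[4-(tosyloxy)phenyl]prop-2-yn-1-ol | OC(C#Cc1ccc(OS(=O)(=O)c2ccc(C)cc2)cc1)(c1ccc(OS(=O)(=O)c2ccc(C)cc2)cc1)c1ccc(OS(=O)(=O)c2ccc(C)cc2)cc1
A1 | alternative 1 | methyl 3-[bis(4-hydroxyphenyl)methyl]-2-chloro-4-(4-hydroxyphenyl)benzoate | COC(=O)c1ccc(-c2ccc(O)cc2)c(C(c2ccc(O)cc2)c2ccc(O)cc2)c1Cl
A2 | alternative 1 | methyl 2-chloro-3-formyl-4-(4-hydroxyphenyl)benzoate | COC(=O)c1ccc(-c2ccc(O)cc2)c(C=O)c1Cl
A3 | alternative 1 | phenol | Oc1ccccc1
A4 | alternative 2 | {3-(hydroxymethyl)-6-[4-(methoxymethoxy)phenyl]-2-{[4-(methoxymethoxy)phenyl]ethynyl}phenyl}bis[4-(methoxymethoxy)phenyl]methanol | OCc1ccc(-c2ccc(OCOC)cc2)c(C(O)(c2ccc(OCOC)cc2)c2ccc(OCOC)cc2)c1C#Cc1ccc(OCOC)cc1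
A5 | alternative 2 | {2-{hydroxybis[4-(methoxymethoxy)phenyl]methyl}-6-(hydroxymethyl)-3-[4-(methoxymethoxy)phenyl]phenyl}[4-(methoxymethoxy)phenyl]methanone | OCc1ccc(-c2ccc(OCOC)cc2)c(C(O)(c2ccc(OCOC)cc2)c2ccc(OCOC)cc2)c1C(=O)c1ccc(OCOC)cc1
A6 | alternative 2 | [diazo(trimethylsilyl)methyl]lithium | [Li]C(=[N+]=[N-])[Si](C)(C)C
A7 | alternative 3 | racemic [5-[(methoxymethoxy)methyl]-2-[4-(methoxymethoxy)phenyl]-6-{[4-(methoxymethoxy)phenyl]ethynyl}cyclohexa-1,4-dien-1-yl][4-(methoxymethoxy)phenyl]methanone | O=C(c1ccc(OCOC)cc1)C1=C(c2ccc(OCOC)cc2)CC=C(COCOC)C1C#Cc1ccc(OCOC)cc1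
A8 | alternative 3 | 1-(methoxymethoxy)-4-{(3Z)-4-[(methoxymethoxy)methyl]hexa-3,5-dien-1-yn-1-yl}benzene | C=C/C(COCOC)=C/C#Cc1ccc(OCOC)cc1
A9 | alternative 3 | 1,3-bis[4-(methoxymethoxy)phenyl]prop-2-yn-1-one | O=C(C#Cc1ccc(OCOC)cc1)c1ccc(OCOC)cc1
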